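**Plan**

- Retrosynthesis: the A‑ring C8–C1′ bond (C1′ = diarylmethine carbon of the side chain) is cut first. Then C1′–C2′ is cut (aldehyde + acetylide), the flavanone C2–aryl bond (chromone + arylboronic acid), and the chain at its carbonyl (Weinreb amide + pentyne).
- Enabling feature: C1′ carries a 4‑hydroxyphenyl ring, so a C1′ carbinol ionises to a planar para‑quinone methide. The phloroglucinol‑type A ring attacks it through C8, which lies between O7–H and the ring oxygen O1. C2′=C3′ is carried as an alkyne so that attack stays at C1′.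
- Forward order: the pyranone ring is closed as a chromone and arylated at C2 to give the flavanone. The chain is made by ynone reduction, alkyne zipper, silylation and addition to the aldehyde. The two halves are then joined, the alkyne is reduced to the E‑alkene and the silyl groups are removed.
- Stereochemistry: C2 comes from a ligand‑controlled Pd conjugate addition and C7′ from a Ru transfer hydrogenation. C1′ comes from a chiral phosphoric acid that turns both C1 epimers of the carbinol into one configuration. The E geometry comes from a Ru trans‑hydrogenation.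

Key step: step 11

Remark: the sense of induction in steps 3 and 7 is assigned by analogy with the accepted models for these catalyst families; should a sense be the opposite, the mirror‑image ligand or catalyst is used.

**Route**

Step 1
Reactants: 1 1-(2,4-dihydroxy-6-methoxyphenyl)ethan-1-one
Product: 2 1-[4-(benzyloxy)-2-hydroxy-6-methoxyphenyl]ethan-1-one
Conditions: BnBr (1.05 equiv), K2CO3, acetone, reflux
Reagents that add atoms: benzyl bromide BrCc1ccccc1
Why: Williamson etherification should take place only at the 4‑OH, because the 2‑OH is held in a hydrogen bond to the ketone and is much less nucleophilic.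

Step 2
Reactants: 2 1-[4-(benzyloxy)-2-hydroxy-6-methoxyphenyl]ethan-1-one
Product: 4 7-(benzyloxy)-5-methoxy-4H-chromen-4-one, via enaminone 3 (not isolated)
Conditions: Me2NCH(OMe)2, toluene, 100 °C; then conc. HCl, CH2Cl2, 40 °C
Reagents that add atoms: N,N-dimethylformamide dimethyl acetal COC(OC)N(C)C
Why: Condensation at the acetyl methyl gives the enaminone, and acid then drives addition of the 2‑OH to the β‑carbon with loss of dimethylamine (the standard enaminone route to chromones, 6‑endo addition–elimination).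

Step 3
Reactants: 4 7-(benzyloxy)-5-methoxy-4H-chromen-4-one; 5 [4-(benzyloxy)phenyl]boronic acid
Product: 6 (2S)-7-(benzyloxy)-2-[4-(benzyloxy)phenyl]-5-methoxy-2,3-dihydro-4H-chromen-4-one
Conditions: Pd(OCOCF3)2 (10 mol %), (R)-t-BuPyOx (12 mol %), NH4PF6 (30 mol %), H2O (5 equiv), ClCH2CH2Cl, 60 °C
Reagents that add atoms: none
Why: Pd(II)/pyridine‑oxazoline‑catalysed asymmetric conjugate addition of an arylboronic acid to a chromone (Hayashi–Miyaura‑type 1,4‑addition) should deliver the aryl group to one face of C2 under ligand control and set the 2S centre.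

Step 4
Reactants: 6 (2S)-7-(benzyloxy)-2-[4-(benzyloxy)phenyl]-5-methoxy-2,3-dihydro-4H-chromen-4-one
Product: 7 (2S)-7-hydroxy-2-(4-hydroxyphenyl)-5-methoxy-2,3-dihydro-4H-chromen-4-one
Conditions: H2 (1 atm), 10 % Pd/C, EtOAc–MeOH, rt
Reagents that add atoms: none
Why: Hydrogenolysis of the two aryl benzyl ethers is a neutral deprotection that should leave the ketone and the base‑sensitive C2 centre untouched.

Step 5
Reactants: 8 3-(4-hydroxyphenyl)propanoic acid
Product: 9 3-(4-hydroxyphenyl)-N-methoxy-N-methylpropanamide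
Conditions: MeNH(OMe)·HCl, EDC·HCl, HOBt (cat.), N-methylmorpholine, CH2Cl2–DMF, 0 °C to rt
Reagents that add atoms: N,O-dimethylhydroxylamine hydrochloride CNOC.Cl
Why: Carbodiimide amide coupling gives the Weinreb amide, and the free phenol is tolerated as it is in peptide couplings of unprotected tyrosine.

Step 6
Reactants: 9 3-(4-hydroxyphenyl)-N-methoxy-N-methylpropanamide; 10 pent-1-yne
Product: 11 1-(4-hydroxyphenyl)oct-4-yn-3-one
Conditions: 10 (3 equiv), n-BuLi (3 equiv), THF, −78 °C; then 9, −78 to 0 °C; aq. NH4Cl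
Reagents that add atoms: none
Why: Weinreb ketone synthesis: one equivalent of acetylide is spent on the phenol, and the chelated tetrahedral adduct prevents a second addition, so the ynone should form on work‑up.

Step 7
Reactants: 11 1-(4-hydroxyphenyl)oct-4-yn-3-one
Product: 12 4-[(3S)-3-hydroxyoct-4-yn-1-yl]phenol
Conditions: Ru[(S,S)-TsDPEN](p-cymene) (1 mol %), i-PrOH, rt
Reagents that add atoms: none
Why: Noyori asymmetric transfer hydrogenation of an α,β‑acetylenic ketone, in which the alkynyl group takes the place of the aryl group of the usual model, should give the (S)‑propargylic alcohol.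

Step 8
Reactants: 12 4-[(3S)-3-hydroxyoct-4-yn-1-yl]phenol
Product: 13 4-[(3R)-3-hydroxyoct-7-yn-1-yl]phenol
Conditions: KH (5 equiv), H2N(CH2)3NH2, THF, 0 °C to rt; aq. NH4Cl
Reagents that add atoms: none
Why: Acetylene zipper isomerisation (potassium 3‑aminopropylamide) walks the triple bond away from the alkoxide to the chain end, where it is trapped as the terminal acetylide; the carbinol centre is not touched and only its descriptor changes from S to R.

Step 9
Reactants: 13 4-[(3R)-3-hydroxyoct-7-yn-1-yl]phenol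
Product: 14 tert-butyl{4-[(3R)-3-{[tert-butyl(dimethyl)silyl]oxy}oct-7-yn-1-yl]phenoxy}dimethylsilane
Conditions: TBSCl (2.5 equiv), imidazole, DMF, rt
Reagents that add atoms: tert-butyldimethylsilyl chloride CC(C)(C)[Si](C)(C)Cl
Why: Standard silylation should cap the phenol and the secondary alcohol and leave the terminal alkyne free.

Step 10
Reactants: 14 tert-butyl{4-[(3R)-3-{[tert-butyl(dimethyl)silyl]oxy}oct-7-yn-1-yl]phenoxy}dimethylsilane; 15 4-[(trimethylsilyl)oxy]benzaldehyde
Product: 17 (7R)-7-{[tert-butyl(dimethyl)silyl]oxy}-9-(4-{[tert-butyl(dimethyl)silyl]oxy}phenyl)-1-(4-hydroxyphenyl)non-2-yn-1-ol (both C1 epimers), via aryl trimethylsilyl ether 16 (not isolated)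
Conditions: n-BuLi, THF, −78 °C; then 15, −78 to 0 °C; aq. NH4Cl; K2CO3 (cat.), MeOH, 0 °C, 10 min
Reagents that add atoms: none
Why: Acetylide addition to the aldehyde builds the C1′–C2′ bond, and the labile aryl O–SiMe3 group is removed by brief methanolysis that should spare the TBS ethers; the new carbinol is left unselective on purpose because step 11 erases it.

Step 11
Reactants: 7 (2S)-7-hydroxy-2-(4-hydroxyphenyl)-5-methoxy-2,3-dihydro-4H-chromen-4-one; 17 (7R)-7-{[tert-butyl(dimethyl)silyl]oxy}-9-(4-{[tert-butyl(dimethyl)silyl]oxy}phenyl)-1-(4-hydroxyphenyl)non-2-yn-1-ol (both C1 epimers)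
Product: 19 (2S)-8-[(1R,7R)-7-{[tert-butyl(dimethyl)silyl]oxy}-9-(4-{[tert-butyl(dimethyl)silyl]oxy}phenyl)-1-(4-hydroxyphenyl)non-2-yn-1-yl]-7-hydroxy-2-(4-hydroxyphenyl)-5-methoxy-2,3-dihydro-4H-chromen-4-one, via alkynyl para-quinone methide 18 (not isolated)
Conditions: 7 (1.2 equiv), TRIP (10 mol %, whichever enantiomer leads to 1R in 19), 4 Å MS, ClCH2CH2Cl–EtOAc (4:1), rt
Reagents that add atoms: none
Why: The phosphoric acid dehydrates both C1 epimers of 17 to the same planar alkynyl para‑quinone methide 18 and holds it by a hydrogen bond to the quinone oxygen while its P=O binds O7–H of 7, so that C8 adds to the methide carbon (1,6‑addition) and the phenol ring re‑aromatises. The closest known reaction type is the chiral‑phosphoric‑acid‑catalysed enantioconvergent Friedel–Crafts arylation of para‑quinone methides generated in situ from racemic para‑hydroxybenzyl alcohols with naphthols and electron‑rich phenols. No ring is closed. The new stereocentre C1′ is set by the catalyst, which shields one face of 18 (1R in 19 because the alkynyl group outranks the aryl group; the same arrangement is 1S in the target), and the resident centres C2 and C7′ are too remote to override it. Attack at C1′ instead of the distal C3′ is secured by the alkyne, since a secondary propargylic terminus is open and the alternative product is an allene that gains no conjugation, whereas an alkene in this place would draw the nucleophile to C3′ to keep a styrene. C8 should be preferred over C6 because it is flanked only by O7–H and the tied‑back ring oxygen O1 while C6 is screened by the 5‑OMe group, whose methyl is turned toward C6 by the peri carbonyl, and the A ring is a far stronger carbon nucleophile than the simple 4‑alkylphenol rings.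

Step 12
Reactants: 19 (2S)-8-[(1R,7R)-7-{[tert-butyl(dimethyl)silyl]oxy}-9-(4-{[tert-butyl(dimethyl)silyl]oxy}phenyl)-1-(4-hydroxyphenyl)non-2-yn-1-yl]-7-hydroxy-2-(4-hydroxyphenyl)-5-methoxy-2,3-dihydro-4H-chromen-4-one
Product: 20 (2S)-8-[(1S,2E,7R)-7-{[tert-butyl(dimethyl)silyl]oxy}-9-(4-{[tert-butyl(dimethyl)silyl]oxy}phenyl)-1-(4-hydroxyphenyl)non-2-en-1-yl]-7-hydroxy-2-(4-hydroxyphenyl)-5-methoxy-2,3-dihydro-4H-chromen-4-one
Conditions: [Cp*Ru(cod)Cl] (5 mol %), AgOTf (5 mol %), H2 (10 bar), CH2Cl2, rt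
Reagents that add atoms: none
Why: Ruthenium‑catalysed trans‑hydrogenation of an internal alkyne should add the two hydrogens to opposite faces and give the E‑alkene while sparing the ketone, the arenes and the silyl ethers; C1′ is not touched and only its descriptor changes from R to S.

Step 13
Reactants: 20 (2S)-8-[(1S,2E,7R)-7-{[tert-butyl(dimethyl)silyl]oxy}-9-(4-{[tert-butyl(dimethyl)silyl]oxy}phenyl)-1-(4-hydroxyphenyl)non-2-en-1-yl]-7-hydroxy-2-(4-hydroxyphenyl)-5-methoxy-2,3-dihydro-4H-chromen-4-one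
Product: 21 (2S)-7-hydroxy-8-[(1S,2E,7R)-7-hydroxy-1,9-bis(4-hydroxyphenyl)non-2-en-1-yl]-2-(4-hydroxyphenyl)-5-methoxy-2,3-dihydro-4H-chromen-4-one
Conditions: HF·pyridine, pyridine, THF, 0 °C to rt
Reagents that add atoms: none
Why: Buffered fluoride desilylation should remove the aryl and the alkyl TBS ether under conditions too mild to open the flavanone or to reverse the Friedel–Crafts bond.

**Compound list**

1 | 1-(2,4-dihydroxy-6-methoxyphenyl)ethan-1-one | CC(=O)c1c(O)cc(O)cc1OC | starting material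
2 | 1-[4-(benzyloxy)-2-hydroxy-6-methoxyphenyl]ethan-1-one | CC(=O)c1c(O)cc(OCc2ccccc2)cc1OC | intermediate
3 | (E)-1-[4-(benzyloxy)-2-hydroxy-6-methoxyphenyl]-3-(dimethylamino)prop-2-en-1-one | CN(C)/C=C/C(=O)c1c(O)cc(OCc2ccccc2)cc1OC | intermediate
4 | 7-(benzyloxy)-5-methoxy-4H-chromen-4-one | O=c1ccoc2cc(OCc3ccccc3)cc(OC)c12 | intermediate
5 | [4-(benzyloxy)phenyl]boronic acid | OB(O)c1ccc(OCc2ccccc2)cc1 | starting material
6 | (2S)-7-(benzyloxy)-2-[4-(benzyloxy)phenyl]-5-methoxy-2,3-dihydro-4H-chromen-4-one | COc1cc(OCc2ccccc2)cc2c1C(=O)C[C@@H](c1ccc(OCc3ccccc3)cc1)O2 | intermediate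
7 | (2S)-7-hydroxy-2-(4-hydroxyphenyl)-5-methoxy-2,3-dihydro-4H-chromen-4-one | COc1cc(O)cc2c1C(=O)C[C@@H](c1ccc(O)cc1)O2 | intermediate
8 | 3-(4-hydroxyphenyl)propanoic acid | OC(=O)CCc1ccc(O)cc1 | starting material
9 | 3-(4-hydroxyphenyl)-N-methoxy-N-methylpropanamide | CON(C)C(=O)CCc1ccc(O)cc1 | intermediate
10 | pent-1-yne | CCCC#C | starting material
11 | 1-(4-hydroxyphenyl)oct-4-yn-3-one | CCCC#CC(=O)CCc1ccc(O)cc1 | intermediate
12 | 4-[(3S)-3-hydroxyoct-4-yn-1-yl]phenol | CCCC#C[C@@H](O)CCc1ccc(O)cc1 | intermediate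
13 | 4-[(3R)-3-hydroxyoct-7-yn-1-yl]phenol | C#CCCC[C@@H](O)CCc1ccc(O)cc1 | intermediate
14 | tert-butyl{4-[(3R)-3-{[tert-butyl(dimethyl)silyl]oxy}oct-7-yn-1-yl]phenoxy}dimethylsilane | C#CCCC[C@@H](O[Si](C)(C)C(C)(C)C)CCc1ccc(O[Si](C)(C)C(C)(C)C)cc1 | intermediate
15 | 4-[(trimethylsilyl)oxy]benzaldehyde | C[Si](C)(C)Oc1ccc(C=O)cc1 | starting material
16 | (7R)-7-{[tert-butyl(dimethyl)silyl]oxy}-9-(4-{[tert-butyl(dimethyl)silyl]oxy}phenyl)-1-{4-[(trimethylsilyl)oxy]phenyl}non-2-yn-1-ol (both C1 epimers) | OC(C#CCCC[C@@H](O[Si](C)(C)C(C)(C)C)CCc1ccc(O[Si](C)(C)C(C)(C)C)cc1)c1ccc(O[Si](C)(C)C)cc1 | intermediate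
17 | (7R)-7-{[tert-butyl(dimethyl)silyl]oxy}-9-(4-{[tert-butyl(dimethyl)silyl]oxy}phenyl)-1-(4-hydroxyphenyl)non-2-yn-1-ol (both C1 epimers) | OC(C#CCCC[C@@H](O[Si](C)(C)C(C)(C)C)CCc1ccc(O[Si](C)(C)C(C)(C)C)cc1)c1ccc(O)cc1 | intermediate
18 | 4-[(7R)-7-{[tert-butyl(dimethyl)silyl]oxy}-9-(4-{[tert-butyl(dimethyl)silyl]oxy}phenyl)non-2-yn-1-ylidene]cyclohexa-2,5-dien-1-one | O=C1C=CC(=CC#CCCC[C@@H](O[Si](C)(C)C(C)(C)C)CCc2ccc(O[Si](C)(C)C(C)(C)C)cc2)C=C1 | intermediate
19 | (2S)-8-[(1R,7R)-7-{[tert-butyl(dimethyl)silyl]oxy}-9-(4-{[tert-butyl(dimethyl)silyl]oxy}phenyl)-1-(4-hydroxyphenyl)non-2-yn-1-yl]-7-hydroxy-2-(4-hydroxyphenyl)-5-methoxy-2,3-dihydro-4H-chromen-4-one | COc1cc(O)c([C@@H](C#CCCC[C@@H](O[Si](C)(C)C(C)(C)C)CCc2ccc(O[Si](C)(C)C(C)(C)C)cc2)c2ccc(O)cc2)c2c1C(=O)C[C@@H](c1ccc(O)cc1)O2 | intermediate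
20 | (2S)-8-[(1S,2E,7R)-7-{[tert-butyl(dimethyl)silyl]oxy}-9-(4-{[tert-butyl(dimethyl)silyl]oxy}phenyl)-1-(4-hydroxyphenyl)non-2-en-1-yl]-7-hydroxy-2-(4-hydroxyphenyl)-5-methoxy-2,3-dihydro-4H-chromen-4-one | COc1cc(O)c([C@@H](/C=C/CCC[C@@H](O[Si](C)(C)C(C)(C)C)CCc2ccc(O[Si](C)(C)C(C)(C)C)cc2)c2ccc(O)cc2)c2c1C(=O)C[C@@H](c1ccc(O)cc1)O2 | intermediate
21 | (2S)-7-hydroxy-8-[(1S,2E,7R)-7-hydroxy-1,9-bis(4-hydroxyphenyl)non-2-en-1-yl]-2-(4-hydroxyphenyl)-5-methoxy-2,3-dihydro-4H-chromen-4-one | COc1cc(O)c([C@@H](/C=C/CCC[C@@H](O)CCc2ccc(O)cc2)c2ccc(O)cc2)c2c1C(=O)C[C@@H](c1ccc(O)cc1)O2 | target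

**Step count and risks**

Total step count: 13. Longest linear sequence: 9 steps (steps 5 to 13, from acid 8).

Steps most likely to fail:

1. Step 11. The catalyst may discriminate the two faces of the quinone methide poorly, attack may leak to C6, or distal addition may give an allene. The fallback is a tethered [3,3] route that sets out from 14 and 7 and comes back at 21.
   - Lithiated 14 is added to 4-[(tert-butyldimethylsilyl)oxy]benzaldehyde to give the tris‑silylated propargylic alcohol F1.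
   - Gold‑catalysed Meyer–Schuster rearrangement turns it into the (E)‑enone F2.
   - Corey–Bakshi–Shibata reduction with the (S)‑oxazaborolidine gives the (3R)‑allylic alcohol F3.
   - Mitsunobu etherification (PPh3, DIAD) of the more acidic 7‑OH of 7 with inversion gives the (3S)‑allyl aryl ether F4.
   - Aromatic Claisen rearrangement (PhNEt2, about 180 °C) through a chair transition state moves the chain to C8, transfers the chirality to C1′ and forms the E‑alkene, giving the C8‑allylated phenol F5.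
   - HF·pyridine then gives 21.

2. Step 12. Over‑reduction, migration of the new double bond into conjugation with an aryl ring, or ruthenium‑promoted addition of O7–H across the alkyne may compete. The fallback is a hydrosilylation–protodesilylation sequence that sets out from 19 and comes back at 21.
   - Fast trans‑hydrosilylation with (EtO)3SiH and [Cp*Ru(MeCN)3]PF6 (CH2Cl2, 0 °C) gives the alkenylsilane F6. It is drawn with silicon on C3′; the C2′ isomer converges to the same alkene.
   - TBAF/CuI in THF then replaces silicon by hydrogen with retention and removes both TBS ethers, which gives 21.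

3. Step 3. Insertion into the electron‑rich chromone may be slow, the boronic acid may protodeboronate, or the enantioselectivity may be low. The fallback is a racemic synthesis with resolution that sets out from 2 and comes back at 6.
   - Claisen–Schmidt condensation of 2 with 4-(benzyloxy)benzaldehyde (KOH, EtOH) gives the 2′‑hydroxychalcone F7.
   - NaOAc in refluxing EtOH closes it by oxa‑Michael addition to the racemic flavanone F8.
   - Preparative HPLC on a polysaccharide chiral stationary phase delivers the (2S)‑enantiomer 6.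

**Further compounds**

F1 | step 11 | (7R)-1,9-bis(4-{[tert-butyl(dimethyl)silyl]oxy}phenyl)-7-{[tert-butyl(dimethyl)silyl]oxy}non-2-yn-1-ol (both C1 epimers) | OC(C#CCCC[C@@H](O[Si](C)(C)C(C)(C)C)CCc1ccc(O[Si](C)(C)C(C)(C)C)cc1)c1ccc(O[Si](C)(C)C(C)(C)C)cc1
F2 | step 11 | (1E,7R)-1,9-bis(4-{[tert-butyl(dimethyl)silyl]oxy}phenyl)-7-{[tert-butyl(dimethyl)silyl]oxy}non-1-en-3-one | O=C(/C=C/c1ccc(O[Si](C)(C)C(C)(C)C)cc1)CCC[C@@H](O[Si](C)(C)C(C)(C)C)CCc1ccc(O[Si](C)(C)C(C)(C)C)cc1
F3 | step 11 | (1E,3R,7R)-1,9-bis(4-{[tert-butyl(dimethyl)silyl]oxy}phenyl)-7-{[tert-butyl(dimethyl)silyl]oxy}non-1-en-3-ol | O[C@@H](/C=C/c1ccc(O[Si](C)(C)C(C)(C)C)cc1)CCC[C@@H](O[Si](C)(C)C(C)(C)C)CCc1ccc(O[Si](C)(C)C(C)(C)C)cc1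
F4 | step 11 | (2S)-7-{[(1E,3S,7R)-1,9-bis(4-{[tert-butyl(dimethyl)silyl]oxy}phenyl)-7-{[tert-butyl(dimethyl)silyl]oxy}non-1-en-3-yl]oxy}-2-(4-hydroxyphenyl)-5-methoxy-2,3-dihydro-4H-chromen-4-one | COc1cc(O[C@H](/C=C/c2ccc(O[Si](C)(C)C(C)(C)C)cc2)CCC[C@@H](O[Si](C)(C)C(C)(C)C)CCc2ccc(O[Si](C)(C)C(C)(C)C)cc2)cc2c1C(=O)C[C@@H](c1ccc(O)cc1)O2
F5 | step 11 | (2S)-8-[(1S,2E,7R)-1,9-bis(4-{[tert-butyl(dimethyl)silyl]oxy}phenyl)-7-{[tert-butyl(dimethyl)silyl]oxy}non-2-en-1-yl]-7-hydroxy-2-(4-hydroxyphenyl)-5-methoxy-2,3-dihydro-4H-chromen-4-one | COc1cc(O)c([C@@H](/C=C/CCC[C@@H](O[Si](C)(C)C(C)(C)C)CCc2ccc(O[Si](C)(C)C(C)(C)C)cc2)c2ccc(O[Si](C)(C)C(C)(C)C)cc2)c2c1C(=O)C[C@@H](c1ccc(O)cc1)O2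
F6 | step 12 | (2S)-8-[(1S,2Z,7R)-7-{[tert-butyl(dimethyl)silyl]oxy}-9-(4-{[tert-butyl(dimethyl)silyl]oxy}phenyl)-1-(4-hydroxyphenyl)-3-(triethoxysilyl)non-2-en-1-yl]-7-hydroxy-2-(4-hydroxyphenyl)-5-methoxy-2,3-dihydro-4H-chromen-4-one | COc1cc(O)c([C@@H](/C=C(/CCC[C@@H](O[Si](C)(C)C(C)(C)C)CCc2ccc(O[Si](C)(C)C(C)(C)C)cc2)[Si](OCC)(OCC)OCC)c2ccc(O)cc2)c2c1C(=O)C[C@@H](c1ccc(O)cc1)O2
F7 | step 3 | (E)-1-[4-(benzyloxy)-2-hydroxy-6-methoxyphenyl]-3-[4-(benzyloxy)phenyl]prop-2-en-1-one | O=C(/C=C/c1ccc(OCc2ccccc2)cc1)c1c(O)cc(OCc2ccccc2)cc1OC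
F8 | step 3 | racemic 7-(benzyloxy)-2-[4-(benzyloxy)phenyl]-5-methoxy-2,3-dihydro-4H-chromen-4-one | COc1cc(OCc2ccccc2)cc2c1C(=O)CC(c1ccc(OCc3ccccc3)cc1)O2
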